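**Retrosynthetic overview**
1. C6–Cl is installed last by invertive deoxychlorination of a 6-epi allylic alcohol; the C2/C9 acetates, C14 butanoate and C12 ketone are already in place.
2. The ten-membered ring (third and last ring formed) is closed by an intramolecular Nozaki–Hiyama–Kishi reaction of a C3 dienyl iodide onto the C2 neopentyl aldehyde (C2–C3 bond, E-C3=C4 preset).
3. The γ-lactone (second ring) comes from hydroxyl-directed epoxidation of a C7=C8 allylic alcohol, then opening of the epoxide at C7 by the C19 tert-butyl ester.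
4. The two fragments are joined at C8–C9 by an intermolecular Nozaki–Hiyama–Kishi coupling of ring A aldehyde (fragment 1) with a trisubstituted alkenyl iodide (fragment 2).
5. Ring A (first ring) comes from a Diels–Alder reaction of a 1-amino-3-siloxydiene with (E)-4,4-dimethoxy-2-methylbut-2-enal; fragment 2 comes from a silyl dienal and a Roche-ester alkyne.

Locants C1–C20 are briarane numbering of the target: ring A = C1, C10–C14; ten-membered ring = C1–C10; lactone = C7, C8, C17, C19, O; C15 = methyl on C1, C16 = methylene on C5, C18 = methyl on C17, C20 = methyl on C11. TBS = tert-butyldimethylsilyl, TIPS = triisopropylsilyl, TMS = trimethylsilyl, Bpin = pinacolboryl.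
Assumption: the named enantiomer of each chiral catalyst (TADDOL in step 4, ProPhenol in step 16) is taken to be the one that gives the drawn absolute configuration; otherwise its antipode is used.

**Fragment 1 (ring A aldehyde 18)**

Step 1
Reactants: 1 2,2-dimethoxyacetaldehyde; 2 2-(triphenylphosphoranylidene)propanal
Product: 3 (E)-4,4-dimethoxy-2-methylbut-2-enal
Conditions: CH2Cl2, rt, 16 h
Reagents that add atoms: none
Why: Wittig olefination with a stabilised formyl ylide gives the E-trisubstituted enal (CHO trans to the acetal carbon), which later fixes C2 and C9 trans on ring A.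

Step 2
Reactants: 4 (E)-4-(dimethylamino)but-3-en-2-one
Product: 6 (E)-1-(dimethylamino)pent-1-en-3-one, via lithium enolate 5 (not isolated)
Conditions: LiN(SiMe3)2, THF, −78 °C; MeI, −78 → 0 °C
Reagents that add atoms: iodomethane CI; lithium bis(trimethylsilyl)amide [Li]N([Si](C)(C)C)[Si](C)(C)C (lithium of 5)
Why: Kinetic deprotonation of the vinylogous amide at its methyl group and SN2 C-methylation of the enolate give the ethyl ketone (the new methyl becomes C20).

Step 3
Reactants: 6 (E)-1-(dimethylamino)pent-1-en-3-one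
Product: 8 (1E,3Z)-3-(TBS-oxy)-N,N-dimethylpenta-1,3-dien-1-amine, via potassium enolate 7 (not isolated)
Conditions: KN(SiMe3)2, THF, −78 °C; t-BuMe2SiCl, −78 °C → rt
Reagents that add atoms: tert-butyldimethylsilyl chloride CC(C)(C)[Si](C)(C)Cl; potassium bis(trimethylsilyl)amide [K]N([Si](C)(C)C)[Si](C)(C)C (potassium of 7)
Why: O-silylation of the Z-enolate (silyl enol ether formation) gives the Rawal-type 1-amino-3-siloxydiene.

Step 4
Reactants: 3 (E)-4,4-dimethoxy-2-methylbut-2-enal; 8 (1E,3Z)-3-(TBS-oxy)-N,N-dimethylpenta-1,3-dien-1-amine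
Product: 10 (1S,6S)-6-(dimethoxymethyl)-1,5-dimethyl-4-oxocyclohex-2-ene-1-carbaldehyde (C5 epimer mixture), via cycloadduct 9 (not isolated)
Conditions: (R,R)-α,α,α′,α′-tetra(1-naphthyl)-TADDOL (20 mol %), toluene, −78 → −20 °C; then AcCl, −78 °C; aq. NaHCO3
Reagents that add atoms: none
Why: Diels–Alder reaction of the aminosiloxydiene with the hydrogen-bond-activated E-enal: the amino group steers C11 to the enal β-carbon (C10), the E geometry fixes C2 and C9 trans, the TADDOL sets the absolute configuration at C1 and C10, and AcCl then expels the amine to unmask the enone (C11 and C14 need no control here).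

Step 5
Reactants: 10 enone aldehyde
Product: 11 (4S,5S)-5-(dimethoxymethyl)-4-(hydroxymethyl)-4,6-dimethylcyclohex-2-en-1-one (C6 epimer mixture)
Conditions: NaBH4, MeOH–CH2Cl2, −78 °C
Reagents that add atoms: none
Why: Chemoselective hydride reduction: at −78 °C the aldehyde is reduced much faster than the cross-conjugated enone, and no stereocentre is touched.

Step 6
Reactants: 11 hydroxymethyl enone
Product: 12 (4S,5S)-4-[(TBS-oxy)methyl]-5-(dimethoxymethyl)-4,6-dimethylcyclohex-2-en-1-one (C6 epimer mixture)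
Conditions: t-BuMe2SiCl, imidazole, DMF, rt
Reagents that add atoms: tert-butyldimethylsilyl chloride CC(C)(C)[Si](C)(C)Cl
Why: Silyl ether formation protects the neopentyl C2 alcohol until the ring closure.

Step 7
Reactants: 12 TBS-protected enone
Product: 14 (4S,5S,6R)-4-[(TBS-oxy)methyl]-5-(dimethoxymethyl)-4,6-dimethylcyclohex-2-en-1-one, via lithium dienolate 13 (not isolated)
Conditions: LiN(i-Pr)2, THF, −78 °C; AcOH in THF, −78 °C
Reagents that add atoms: lithium diisopropylamide [Li]N(C(C)C)C(C)C (lithium of 13)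
Why: Kinetic enolate protonation: the only acidic site is C11 (C1 is quaternary), and the dienolate is protonated from the α-face, anti to the adjacent C10 side chain and the C15 methyl, which places the C20 methyl β and cis to C9 (11R).

Step 8
Reactants: 14 enone with C11 set
Product: 16 (2R,3S,4S,5S)-4-[(TBS-oxy)methyl]-3-(dimethoxymethyl)-5-hydroxy-2,4-dimethylcyclohexan-1-one, via C14 pinacol boronate 15 (not isolated)
Conditions: CuCl (5 mol %), DPEphos (5 mol %), NaOt-Bu (10 mol %), B2pin2, MeOH (2 equiv), THF, rt; then 30% H2O2, aq. NaHCO3, 0 °C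
Reagents that add atoms: bis(pinacolato)diboron CC1(C)OB(OC1(C)C)B1OC(C)(C)C(C)(C)O1 (boron of 15); hydrogen peroxide OO (oxygen of 16)
Why: Copper-catalysed conjugate borylation and stereoretentive C–B oxidation: the boryl-copper adds to C14 from the α-face, opposite the β-oriented C15 methyl, C10 side chain and C20 methyl, giving the 14α-hydroxyl (14S).

Step 9
Reactants: 16 β-hydroxy ketone
Product: 17 (1S,2S,3S,4R)-2-[(TBS-oxy)methyl]-3-(dimethoxymethyl)-2,4-dimethyl-5-oxocyclohexyl butanoate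
Conditions: (n-PrCO)2O, pyridine, DMAP (0.1 equiv), CH2Cl2, 0 °C → rt
Reagents that add atoms: butanoic anhydride CCCC(=O)OC(=O)CCC
Why: DMAP-catalysed acylation installs the C14 butanoate; bases stronger than pyridine are avoided from here on because the product is a β-acyloxy ketone.

Step 10
Reactants: 17 butanoate acetal
Product: 18 (1S,2S,3S,4R)-2-[(TBS-oxy)methyl]-3-formyl-2,4-dimethyl-5-oxocyclohexyl butanoate (fragment 1; briarane 1S,10S,11R,14S)
Conditions: PPTS, acetone–H2O (10:1), rt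
Reagents that add atoms: water O
Why: Mild acid-catalysed acetal hydrolysis frees the C9 aldehyde while the silyl ether and the ester survive.

**Fragment 2 (alkenyl iodide 34)**

Step 11
Reactants: 19 2-bromoprop-2-en-1-ol; 20 (E)-trimethyl[2-(pinacolboryl)ethenyl]silane
Product: 21 (E)-2-methylidene-4-(trimethylsilyl)but-3-en-1-ol
Conditions: Pd(PPh3)4 (5 mol %), K2CO3, THF–H2O, 60 °C
Reagents that add atoms: none
Why: Suzuki–Miyaura cross-coupling of the alkenyl bromide with the alkenylboronate proceeds with retention and gives the E-silyl diene (C3–C5, C16).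

Step 12
Reactants: 21 dienol
Product: 22 (E)-2-methylidene-4-(trimethylsilyl)but-3-enal
Conditions: MnO2, CH2Cl2, rt; used at once
Reagents that add atoms: none
Why: Allylic alcohol oxidation with MnO2 gives the 2-substituted acrolein (C6 aldehyde) without isomerising the diene.

Step 13
Reactants: 23 methyl (S)-3-hydroxy-2-methylpropanoate
Product: 24 methyl (S)-3-(TBS-oxy)-2-methylpropanoate
Conditions: t-BuMe2SiCl, imidazole, CH2Cl2, rt
Reagents that add atoms: tert-butyldimethylsilyl chloride CC(C)(C)[Si](C)(C)Cl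
Why: Silyl ether formation protects the future C19 oxygen; the stereocentre (future C17) comes from the chiral pool.

Step 14
Reactants: 24 silyl ether ester
Product: 25 (S)-3-(TBS-oxy)-2-methylpropanal
Conditions: i-Bu2AlH, CH2Cl2, −78 °C; aq. potassium sodium tartrate
Reagents that add atoms: none
Why: Partial ester reduction stops at the aldehyde through the stable tetrahedral aluminium hemiacetal at −78 °C, and the α-stereocentre is kept by using the aldehyde at once.

Step 15
Reactants: 25 aldehyde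
Product: 26 (R)-tert-butyldimethyl[(2-methylbut-3-yn-1-yl)oxy]silane
Conditions: dimethyl (1-diazo-2-oxopropyl)phosphonate, K2CO3, MeOH, 0 °C → rt
Reagents that add atoms: dimethyl (1-diazo-2-oxopropyl)phosphonate COP(=O)(OC)C(=[N+]=[N-])C(C)=O
Why: Seyferth–Gilbert homologation with the Ohira–Bestmann reagent converts the aldehyde into the terminal alkyne (new carbon = C7) under conditions mild enough to keep the α-stereocentre.

Step 16
Reactants: 22 (E)-2-methylidene-4-(trimethylsilyl)but-3-enal; 26 (R)-alkyne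
Product: 28 (1E,4R,7R)-8-(TBS-oxy)-7-methyl-3-methylidene-1-(trimethylsilyl)oct-1-en-5-yn-4-ol, via alkynylzinc 27 (not isolated)
Conditions: Me2Zn, (S,S)-ProPhenol (20 mol %), Ph3PO (40 mol %), toluene, 0 °C
Reagents that add atoms: dimethylzinc C[Zn]C (methylzinc of 27)
Why: Catalytic asymmetric alkynylation (Trost ProPhenol–zinc): the alkynylzinc adds to one face of the enal under ligand control and sets the C6 carbinol (6R), the centre later inverted by chloride.

Step 17
Reactants: 28 propargylic alcohol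
Product: 29 (1E,4R,7R)-8-(TBS-oxy)-7-methyl-3-methylidene-4-(TIPS-oxy)-1-(trimethylsilyl)oct-1-en-5-yne
Conditions: i-Pr3SiOTf, 2,6-lutidine, CH2Cl2, −78 → 0 °C
Reagents that add atoms: triisopropylsilyl trifluoromethanesulfonate CC(C)[Si](OS(=O)(=O)C(F)(F)F)(C(C)C)C(C)C
Why: Silyl ether formation gives a bulky, acid-robust C6 protecting group that also biases the next step sterically.

Step 18
Reactants: 29 TIPS-protected alkyne
Product: 31 (1E,4S,5E,7S)-8-(TBS-oxy)-6-iodo-7-methyl-3-methylidene-4-(TIPS-oxy)-1-(trimethylsilyl)octa-1,5-diene, via alkenylzirconocene 30 (not isolated)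
Conditions: Cp2Zr(H)Cl, THF, rt; I2, 0 °C
Reagents that add atoms: chlorobis(cyclopentadienyl)hydridozirconium [H][Zr](Cl)(C1C=CC=C1)C1C=CC=C1 (hydrogen at C7, zirconium of 30); iodine II
Why: Hydrozirconation–iodination: syn addition of Zr–H places zirconium at C8, remote from the bulky C6 silyloxy group, and iodinolysis with retention gives the iodoalkene with iodine trans and C17 cis to C6.

Step 19
Reactants: 31 alkenyl iodide bis-silyl ether
Product: 32 (2S,3E,5S,7E)-3-iodo-2-methyl-6-methylidene-5-(TIPS-oxy)-8-(trimethylsilyl)octa-3,7-dien-1-ol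
Conditions: camphorsulfonic acid (10 mol %), MeOH–CH2Cl2, 0 °C
Reagents that add atoms: none
Why: Acid-catalysed methanolysis removes the primary TBS ether selectively, the secondary TIPS ether and the vinylsilane being far slower.

Step 20
Reactants: 32 primary alcohol
Product: 33 (2S,3E,5S,7E)-3-iodo-2-methyl-6-methylidene-5-(TIPS-oxy)-8-(trimethylsilyl)octa-3,7-dienoic acid
Conditions: TEMPO (20 mol %), PhI(OAc)2, MeCN–pH 7 buffer, rt
Reagents that add atoms: water O
Why: TEMPO/PhI(OAc)2 oxidation takes the primary alcohol through the aldehyde hydrate to the acid under near-neutral conditions that spare the C17 stereocentre.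

Step 21
Reactants: 33 acid
Product: 34 tert-butyl (2S,3E,5S,7E)-3-iodo-2-methyl-6-methylidene-5-(TIPS-oxy)-8-(trimethylsilyl)octa-3,7-dienoate (fragment 2)
Conditions: tert-butyl 2,2,2-trichloroacetimidate, CH2Cl2–cyclohexane, rt
Reagents that add atoms: tert-butyl 2,2,2-trichloroacetimidate CC(C)(C)OC(=N)C(Cl)(Cl)Cl
Why: O-alkylation of the acid by the imidate gives the tert-butyl ester, chosen so that the C19 carbonyl cannot lactonise onto the future C9 hydroxyl.

**Union and endgame**

Step 22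
Reactants: 18 ring A aldehyde; 34 alkenyl iodide
Product: 35 C8–C9 coupled allylic alcohol (9-OH; E-C7=C8; 6-OTIPS; C2–OTBS; tert-butyl ester at C19; E-vinyl-TMS at C3)
Conditions: CrCl2 (6 equiv), NiCl2 (2 mol %), DMSO, rt
Reagents that add atoms: none
Why: Nozaki–Hiyama–Kishi coupling: zerovalent nickel formed in situ inserts into the C8–I bond, transmetalation to chromium gives an aldehyde-selective alkenyl nucleophile (ketone and esters untouched), and Felkin–Anh attack anti to the quaternary C1 sets the 9-OH configuration with the alkene geometry retained.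

Step 23
Reactants: 35 allylic alcohol
Product: 37 γ-lactone diol (lactone O on C7; 8-OH; 9-OH; 17-methyl cis to 8-OH; 6-OTIPS; C2–OTBS), via epoxy alcohol 36 (not isolated)
Conditions: VO(acac)2 (10 mol %), t-BuOOH, CH2Cl2, 0 °C; then camphorsulfonic acid (20 mol %), 0 °C → rt
Reagents that add atoms: tert-butyl hydroperoxide CC(C)(C)OO
Why: Hydroxyl-directed epoxidation is chemoselective for the allylic alcohol alkene and erythro-selective for this 2-substituted allylic alcohol (A1,2 strain), which fixes C8; acid then lets the tert-butyl ester carbonyl open the epoxide at C7 with inversion (loss of isobutene), giving the lactone with C6 and C9 trans.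

Step 24
Reactants: 37 lactone diol
Product: 38 9-acetate of 37
Conditions: Ac2O, pyridine, DMAP (0.2 equiv), CH2Cl2, 0 °C → rt
Reagents that add atoms: acetic anhydride CC(=O)OC(C)=O
Why: Acylation of the secondary C9 alcohol (the tertiary C8 alcohol does not react) installs the 9-acetate and removes the risk of translactonisation to O9.

Step 25
Reactants: 38 vinylsilane
Product: 39 (E)-C3 dienyl iodide
Conditions: N-iodosuccinimide, (CF3)2CHOH, 0 °C, 5 min
Reagents that add atoms: N-iodosuccinimide O=C1CCC(=O)N1I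
Why: Iododesilylation (ipso attack on the vinylsilane through a β-silyl cation) gives the dienyl iodide with retention of the E geometry.

Step 26
Reactants: 39 dienyl iodide
Product: 40 C2 primary alcohol
Conditions: HF·pyridine, pyridine, THF, 0 °C
Reagents that add atoms: none
Why: Fluoride-mediated desilylation cleaves the primary TBS ether while the hindered secondary TIPS ether survives.

Step 27
Reactants: 40 primary alcohol
Product: 41 C2 aldehyde (seco-aldehyde)
Conditions: Dess–Martin periodinane, NaHCO3, CH2Cl2, 0 °C → rt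
Reagents that add atoms: none
Why: Dess–Martin oxidation gives the non-enolisable neopentyl aldehyde without touching the tertiary alcohol.

Step 28
Reactants: 41 seco-aldehyde
Product: 42 macrocyclic 2-alcohol (ten-membered ring closed; 9-OAc; 6-OTIPS)
Conditions: CrCl2 (15 equiv), NiCl2 (2 mol %), DMSO–THF, 0.002 M, syringe-pump addition, rt
Reagents that add atoms: none
Why: Intramolecular Nozaki–Hiyama–Kishi macrocyclization under high dilution: the dienylchromium from the C3 iodide adds to the C2 aldehyde, closing the ten-membered ring with E-C3=C4 preset; the C2 configuration is set by the conformation of the closing ring and must be verified.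

Step 29
Reactants: 42 macrocyclic alcohol
Product: 43 2,9-diacetate (6-OTIPS)
Conditions: Ac2O, pyridine, DMAP (cat.), CH2Cl2, 0 °C
Reagents that add atoms: acetic anhydride CC(=O)OC(C)=O
Why: Acylation of the allylic C2 alcohol gives the 2-acetate while the tertiary C8 alcohol stays free.

Step 30
Reactants: 43 diacetate silyl ether
Product: 44 6-epi-alcohol (C6–OH opposite to the C6–Cl of the target)
Conditions: HF·pyridine, THF, 0 °C → rt
Reagents that add atoms: none
Why: Desilylation of the allylic TIPS ether under non-basic conditions is tolerated by the β-acyloxy ketone and the acetates.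

Step 31
Reactants: 44 6-epi-alcohol
Product: 45 target CNP0283653.2
Conditions: Cl3CC(O)CCl3, PPh3, 2,6-di-tert-butylpyridine, CH2Cl2, −20 → 0 °C
Reagents that add atoms: hexachloroacetone O=C(C(Cl)(Cl)Cl)C(Cl)(Cl)Cl
Why: Appel-type deoxychlorination (Magid conditions) converts the allylic alcohol through its alkoxyphosphonium salt into the chloride by SN2 with inversion at C6 and little allylic transposition.

**Compound list**
1 | 2,2-dimethoxyacetaldehyde | COC(OC)C=O | starting material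
2 | 2-(triphenylphosphoranylidene)propanal | CC(C=O)=P(c1ccccc1)(c1ccccc1)c1ccccc1 | starting material
3 | (E)-4,4-dimethoxy-2-methylbut-2-enal | O=C/C(C)=C/C(OC)OC | intermediate
4 | (E)-4-(dimethylamino)but-3-en-2-one | CC(=O)/C=C/N(C)C | starting material
5 | lithium (E)-4-(dimethylamino)buta-1,3-dien-2-olate | C=C(O[Li])/C=C/N(C)C | intermediate (not isolated)
6 | (E)-1-(dimethylamino)pent-1-en-3-one | CCC(=O)/C=C/N(C)C | intermediate
7 | potassium (1E,3Z)-1-(dimethylamino)penta-1,3-dien-3-olate | C/C=C(O[K])/C=C/N(C)C | intermediate (not isolated)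
8 | (1E,3Z)-3-(TBS-oxy)-N,N-dimethylpenta-1,3-dien-1-amine | C/C=C(O[Si](C)(C)C(C)(C)C)/C=C/N(C)C | intermediate
9 | Diels–Alder adduct, (1R,6S)-4-(TBS-oxy)-2-(dimethylamino)-6-(dimethoxymethyl)-1,5-dimethylcyclohex-3-ene-1-carbaldehyde (C2, C5 mixtures) | O=C[C@]1(C)[C@@H](C(OC)OC)C(C)C(O[Si](C)(C)C(C)(C)C)=CC1N(C)C | intermediate (not isolated)
10 | (1S,6S)-6-(dimethoxymethyl)-1,5-dimethyl-4-oxocyclohex-2-ene-1-carbaldehyde (C5 mixture) | O=C[C@]1(C)[C@@H](C(OC)OC)C(C)C(=O)C=C1 | intermediate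
11 | (4S,5S)-5-(dimethoxymethyl)-4-(hydroxymethyl)-4,6-dimethylcyclohex-2-en-1-one (C6 mixture) | OC[C@]1(C)[C@@H](C(OC)OC)C(C)C(=O)C=C1 | intermediate
12 | (4S,5S)-4-[(TBS-oxy)methyl]-5-(dimethoxymethyl)-4,6-dimethylcyclohex-2-en-1-one (C6 mixture) | CC(C)(C)[Si](C)(C)OC[C@]1(C)[C@@H](C(OC)OC)C(C)C(=O)C=C1 | intermediate
13 | lithium dienolate of 12 | CC(C)(C)[Si](C)(C)OC[C@]1(C)[C@@H](C(OC)OC)C(C)=C(O[Li])C=C1 | intermediate (not isolated)
14 | (4S,5S,6R)-4-[(TBS-oxy)methyl]-5-(dimethoxymethyl)-4,6-dimethylcyclohex-2-en-1-one | CC(C)(C)[Si](C)(C)OC[C@]1(C)[C@@H](C(OC)OC)[C@@H](C)C(=O)C=C1 | intermediate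
15 | (2R,3S,4S,5S)-4-[(TBS-oxy)methyl]-3-(dimethoxymethyl)-2,4-dimethyl-5-(Bpin)cyclohexan-1-one | CC(C)(C)[Si](C)(C)OC[C@]1(C)[C@@H](C(OC)OC)[C@@H](C)C(=O)C[C@@H]1B2OC(C)(C)C(C)(C)O2 | intermediate (not isolated)
16 | (2R,3S,4S,5S)-4-[(TBS-oxy)methyl]-3-(dimethoxymethyl)-5-hydroxy-2,4-dimethylcyclohexan-1-one | CC(C)(C)[Si](C)(C)OC[C@]1(C)[C@@H](C(OC)OC)[C@@H](C)C(=O)C[C@@H]1O | intermediate
17 | (1S,2S,3S,4R)-2-[(TBS-oxy)methyl]-3-(dimethoxymethyl)-2,4-dimethyl-5-oxocyclohexyl butanoate | CC(C)(C)[Si](C)(C)OC[C@]1(C)[C@@H](C(OC)OC)[C@@H](C)C(=O)C[C@@H]1OC(=O)CCC | intermediate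
18 | (1S,2S,3S,4R)-2-[(TBS-oxy)methyl]-3-formyl-2,4-dimethyl-5-oxocyclohexyl butanoate (fragment 1) | CC(C)(C)[Si](C)(C)OC[C@]1(C)[C@@H](C=O)[C@@H](C)C(=O)C[C@@H]1OC(=O)CCC | intermediate
19 | 2-bromoprop-2-en-1-ol | OCC(Br)=C | starting material
20 | (E)-trimethyl[2-(4,4,5,5-tetramethyl-1,3,2-dioxaborolan-2-yl)ethenyl]silane | C[Si](C)(C)/C=C/B1OC(C)(C)C(C)(C)O1 | starting material
21 | (E)-2-methylidene-4-(trimethylsilyl)but-3-en-1-ol | C[Si](C)(C)/C=C/C(=C)CO | intermediate
22 | (E)-2-methylidene-4-(trimethylsilyl)but-3-enal | C[Si](C)(C)/C=C/C(=C)C=O | intermediate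
23 | methyl (S)-3-hydroxy-2-methylpropanoate | COC(=O)[C@@H](C)CO | starting material
24 | methyl (S)-3-(TBS-oxy)-2-methylpropanoate | COC(=O)[C@@H](C)CO[Si](C)(C)C(C)(C)C | intermediate
25 | (S)-3-(TBS-oxy)-2-methylpropanal | O=C[C@@H](C)CO[Si](C)(C)C(C)(C)C | intermediate
26 | (R)-tert-butyldimethyl[(2-methylbut-3-yn-1-yl)oxy]silane | C#C[C@@H](C)CO[Si](C)(C)C(C)(C)C | intermediate
27 | methylzinc acetylide of 26 | C[Zn]C#C[C@@H](C)CO[Si](C)(C)C(C)(C)C | intermediate (not isolated)
28 | (1E,4R,7R)-8-(TBS-oxy)-7-methyl-3-methylidene-1-(trimethylsilyl)oct-1-en-5-yn-4-ol | C[Si](C)(C)/C=C/C(=C)[C@@H](O)C#C[C@@H](C)CO[Si](C)(C)C(C)(C)C | intermediate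
29 | (1E,4R,7R)-8-(TBS-oxy)-7-methyl-3-methylidene-4-(TIPS-oxy)-1-(trimethylsilyl)oct-1-en-5-yne | C[Si](C)(C)/C=C/C(=C)[C@@H](O[Si](C(C)C)(C(C)C)C(C)C)C#C[C@@H](C)CO[Si](C)(C)C(C)(C)C | intermediate
30 | C8 alkenylzirconocene chloride from 29 (Zr trans to C6) | C[Si](C)(C)/C=C/C(=C)[C@@H](O[Si](C(C)C)(C(C)C)C(C)C)/C=C(/[Zr](Cl)(C1C=CC=C1)C1C=CC=C1)[C@@H](C)CO[Si](C)(C)C(C)(C)C | intermediate (not isolated)
31 | (1E,4S,5E,7S)-8-(TBS-oxy)-6-iodo-7-methyl-3-methylidene-4-(TIPS-oxy)-1-(trimethylsilyl)octa-1,5-diene | C[Si](C)(C)/C=C/C(=C)[C@@H](O[Si](C(C)C)(C(C)C)C(C)C)/C=C(/I)[C@@H](C)CO[Si](C)(C)C(C)(C)C | intermediate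
32 | (2S,3E,5S,7E)-3-iodo-2-methyl-6-methylidene-5-(TIPS-oxy)-8-(trimethylsilyl)octa-3,7-dien-1-ol | C[Si](C)(C)/C=C/C(=C)[C@@H](O[Si](C(C)C)(C(C)C)C(C)C)/C=C(/I)[C@@H](C)CO | intermediate
33 | (2S,3E,5S,7E)-3-iodo-2-methyl-6-methylidene-5-(TIPS-oxy)-8-(trimethylsilyl)octa-3,7-dienoic acid | C[Si](C)(C)/C=C/C(=C)[C@@H](O[Si](C(C)C)(C(C)C)C(C)C)/C=C(/I)[C@@H](C)C(=O)O | intermediate
34 | tert-butyl (2S,3E,5S,7E)-3-iodo-2-methyl-6-methylidene-5-(TIPS-oxy)-8-(trimethylsilyl)octa-3,7-dienoate (fragment 2) | C[Si](C)(C)/C=C/C(=C)[C@@H](O[Si](C(C)C)(C(C)C)C(C)C)/C=C(/I)[C@@H](C)C(=O)OC(C)(C)C | intermediate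
35 | C8–C9 coupled allylic alcohol (9-OH; E-C7=C8; 6-OTIPS; C2–OTBS; tert-butyl ester; vinyl-TMS) | C[Si](C)(C)/C=C/C(=C)[C@@H](O[Si](C(C)C)(C(C)C)C(C)C)/C=C(/[C@H](O)[C@H]1[C@@H](C)C(=O)C[C@H](OC(=O)CCC)[C@]1(C)CO[Si](C)(C)C(C)(C)C)[C@@H](C)C(=O)OC(C)(C)C | intermediate
36 | 7,8-epoxide of 35 | C[Si](C)(C)/C=C/C(=C)[C@@H](O[Si](C(C)C)(C(C)C)C(C)C)[C@H]1O[C@@]1([C@H](O)[C@H]2[C@@H](C)C(=O)C[C@H](OC(=O)CCC)[C@]2(C)CO[Si](C)(C)C(C)(C)C)[C@@H](C)C(=O)OC(C)(C)C | intermediate (not isolated)
37 | γ-lactone 8,9-diol (6-OTIPS; C2–OTBS; vinyl-TMS) | C[Si](C)(C)/C=C/C(=C)[C@@H](O[Si](C(C)C)(C(C)C)C(C)C)[C@@H]1OC(=O)[C@H](C)[C@@]1(O)[C@H](O)[C@H]2[C@@H](C)C(=O)C[C@H](OC(=O)CCC)[C@]2(C)CO[Si](C)(C)C(C)(C)C | intermediate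
38 | 9-acetate of 37 | C[Si](C)(C)/C=C/C(=C)[C@@H](O[Si](C(C)C)(C(C)C)C(C)C)[C@@H]1OC(=O)[C@H](C)[C@@]1(O)[C@H](OC(C)=O)[C@H]2[C@@H](C)C(=O)C[C@H](OC(=O)CCC)[C@]2(C)CO[Si](C)(C)C(C)(C)C | intermediate
39 | (E)-C3 dienyl iodide (C2–OTBS) | I/C=C/C(=C)[C@@H](O[Si](C(C)C)(C(C)C)C(C)C)[C@@H]1OC(=O)[C@H](C)[C@@]1(O)[C@H](OC(C)=O)[C@H]2[C@@H](C)C(=O)C[C@H](OC(=O)CCC)[C@]2(C)CO[Si](C)(C)C(C)(C)C | intermediate
40 | dienyl iodide with free C2 primary alcohol | I/C=C/C(=C)[C@@H](O[Si](C(C)C)(C(C)C)C(C)C)[C@@H]1OC(=O)[C@H](C)[C@@]1(O)[C@H](OC(C)=O)[C@H]2[C@@H](C)C(=O)C[C@H](OC(=O)CCC)[C@]2(C)CO | intermediate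
41 | seco-aldehyde (C2–CHO; C3–I) | I/C=C/C(=C)[C@@H](O[Si](C(C)C)(C(C)C)C(C)C)[C@@H]1OC(=O)[C@H](C)[C@@]1(O)[C@H](OC(C)=O)[C@H]2[C@@H](C)C(=O)C[C@H](OC(=O)CCC)[C@]2(C)C=O | intermediate
42 | macrocyclic 2-alcohol (9-OAc; 6-OTIPS) | C=C1/C=C/[C@@H](O)[C@]2(C)[C@@H]([C@@H](OC(C)=O)[C@]3(O)[C@@H](C)C(=O)O[C@H]3[C@@H]1O[Si](C(C)C)(C(C)C)C(C)C)[C@@H](C)C(=O)C[C@@H]2OC(=O)CCC | intermediate
43 | macrocyclic 2,9-diacetate (6-OTIPS) | C=C1/C=C/[C@@H](OC(C)=O)[C@]2(C)[C@@H]([C@@H](OC(C)=O)[C@]3(O)[C@@H](C)C(=O)O[C@H]3[C@@H]1O[Si](C(C)C)(C(C)C)C(C)C)[C@@H](C)C(=O)C[C@@H]2OC(=O)CCC | intermediate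
44 | 6-epi-alcohol (2,9-diacetate; 6-OH opposite to target C6–Cl) | C=C1/C=C/[C@@H](OC(C)=O)[C@]2(C)[C@@H]([C@@H](OC(C)=O)[C@]3(O)[C@@H](C)C(=O)O[C@H]3[C@@H]1O)[C@@H](C)C(=O)C[C@@H]2OC(=O)CCC | intermediate
45 | CNP0283653.2 | C=C1/C=C/[C@@H](OC(C)=O)[C@]2(C)[C@@H]([C@@H](OC(C)=O)[C@]3(O)[C@@H](C)C(=O)O[C@H]3[C@H]1Cl)[C@@H](C)C(=O)C[C@@H]2OC(=O)CCC | target

**Totals**
Total step count: 31.
Longest linear sequence: 19 steps (steps 13–21 then 22–31; equally steps 2–10 then 22–31), i.e. 19/31 = 0.61 of the total.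

**Three steps most likely to fail**

Step 18 (hydrozirconation–iodination). Both alkyne carbons carry branched substituents, so zirconium may add partly at C7, and the diene may compete. The fallback sets out from 29 and comes back at 31. Copper-catalysed formal hydroboration (CuCl, P(t-Bu)3, NaOt-Bu, B2pin2, MeOH, THF) uses the propargylic oxygen to direct boron electronically to C8 with syn addition and gives the C8 alkenyl pinacol boronate F1. Iododeboronation of F1 with I2/NaOH (retention) then gives 31.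

Step 28 (ten-membered ring closure). Besides oligomerisation, the C2 configuration is not predictable with confidence. The fallback sets out from 41 and comes back at 43. If the ring closes mainly to the C2 epimer, the 2-epi macrocyclic alcohol F2, this is not acetylated directly. Instead it is esterified with acetic acid under Mitsunobu conditions (PPh3, diisopropyl azodicarboxylate, toluene, 0 °C), an SN2 esterification that inverts C2 and installs the acetate in one operation.

Step 31 (allylic deoxychlorination). The alkoxyphosphonium salt may react by allylic transposition to C16 or eliminate, and the tertiary C8 hydroxyl is a bystander. The fallback sets out from 44 and comes back at 45. The 1,3-related C6 and C8 hydroxyls are tied together as the six-membered cyclic sulfite F3 (SOCl2, pyridine, CH2Cl2, −40 °C). Heating F3 with LiCl in DMF opens it by SN2 attack of chloride at the allylic C6 with inversion, and aqueous work-up hydrolyses the C8 sulfite half-ester with loss of SO2.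

**Further compounds**
F1 | step 18 | (1E,4S,5E,7S)-8-(TBS-oxy)-7-methyl-3-methylidene-6-(Bpin)-4-(TIPS-oxy)-1-(trimethylsilyl)octa-1,5-diene (boron trans to C6) | C[Si](C)(C)/C=C/C(=C)[C@@H](O[Si](C(C)C)(C(C)C)C(C)C)/C=C(/B1OC(C)(C)C(C)(C)O1)[C@@H](C)CO[Si](C)(C)C(C)(C)C
F2 | step 28 | 2-epi macrocyclic alcohol (C2 epimer of 42) | C=C1/C=C/[C@H](O)[C@]2(C)[C@@H]([C@@H](OC(C)=O)[C@]3(O)[C@@H](C)C(=O)O[C@H]3[C@@H]1O[Si](C(C)C)(C(C)C)C(C)C)[C@@H](C)C(=O)C[C@@H]2OC(=O)CCC
F3 | step 31 | 6,8-O-cyclic sulfite of 44 | C=C1/C=C/[C@@H](OC(C)=O)[C@]2(C)[C@@H]([C@@H](OC(C)=O)[C@]3(OS(=O)O4)[C@@H](C)C(=O)O[C@H]3[C@@H]14)[C@@H](C)C(=O)C[C@@H]2OC(=O)CCC
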